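A small charge of second catalyst, 10 µM, stands against 18.0 mM of reagent in each of these flasks.

in all of them: free catalyst 100 µM; second catalyst 10 µM
- epsilon: substrate 28 mM; reagent 18 mM; run made earlier
- theta: substrate 44 mM; reagent 18 mM; run made earlier
- flask: substrate 20 mM; reagent 18.0 mM; time 20 min

- epsilon (time / min: target / %, isomer of the product / %): 1.33: 3.3, 1.7; 4.00: 5.5, 10.4; 8.00: 6.1, 23.3; 10.0: 4.9, 29.9; 15.0: 3.8, 40.3; 20.0: 4.5, 46.5
- theta (time / min: target / %, isomer of the product / %): 3.00: 3.8, 5.3; 6.00: 3.1, 11.9; 10.0: 2.9, 19.7; 12.0: 3.0, 21.6; 15.0: 3.5, 25.6; 20.0: 2.7, 30.6

(readings scatter by 0.5 percentage points)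

- ratio of target to isomer of the product at 30 s
- ratio of target to isomer of the product at 3.0 min
- ratio of target to isomer of the product at 20 min
- which of target and isomer of the product there is more of at 20 min

- candidate steps: second catalyst + open intermediate <-> catalyst intermediate; target -> over-reaction product; substrate + free catalyst -> free catalyst + open intermediate; reagent + catalyst intermediate -> second catalyst + target; target <-> isomer of the product

By 20.0 min the epsilon run has made 14.3 mM of target plus isomer of the product from 28 mM of substrate, and the theta run 14.7 mM from 44 mM. The flow therefore does not follow the substrate, but it does slow: the epsilon run makes 1.11 mM min⁻¹ up to 4.00 min and 0.386 mM min⁻¹ from 15.0 min on. As a first reckoning the feed into target is frozen as steady, with target draining into isomer, and that slowing is set aside.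

Such a pool fills with a time constant. It is read as the share of target in target plus isomer, times the elapsed time, at 4.00 min in the epsilon run: the lifetime of target, τ = 1.38 min. With a steady feed the ratio folds into x = t/τ, the lifetimes elapsed, and [target]/[isomer of the product] = (1 − e^−x)/(x − 1 + e^−x).

For the flask, x is 0.361, 2.17 and 14.5, which gives ratios of 5.22, 0.691 and 0.0743, with isomer ahead at the end. The test stands on scattered readings. At 1.33 min the curve gives 1.79 and the epsilon readings 1.94. At 20.0 min the epsilon and theta readings give 0.0968 and 0.0882, both above the curve, but their target readings of 4.5% and 2.7% carry a scatter of 0.5 percentage points, so these gaps do not show that one number falls short.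

The forecast gives 5.2, 0.7 and 0.09, with isomer of the product ahead. Its late value rests on “the slow reverse step”, which the curve here does not contain, and it stands above the curve's value.

    second catalyst + open intermediate ⇌ catalyst intermediate (K = 24000 M⁻¹, k = 1700 M⁻¹ s⁻¹)
    target → over-reaction product (k = 8.30 × 10⁻⁶ s⁻¹)
    substrate + free catalyst → free catalyst + open intermediate (k = 69.0 M⁻¹ s⁻¹)
    reagent + catalyst intermediate → second catalyst + target (k = 140 M⁻¹ s⁻¹)
    target ⇌ isomer of the product (K = 23.0, k = 0.0120 s⁻¹)

The flask gives 6.71, 0.784 and 0.0786, with isomer of the product at 65.3% against 5.13% of target. The catalyst intermediate, the resting state of the second catalyst, holds 94.2% of that charge at 20.0 min. Target equals isomer in the flask at 2.48 min, which is x = 1.80. A neighbouring flask with 0.0025 mM of second catalyst, a quarter of the charge, has the same x of 2.17 at 3.0 min, where the curve says 0.691, and it gives 0.812.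

The data stem from a simulated flask from invented constants, and the scatter is random.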